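## Structural features

The target, C22H24O6, is 7-allyl-5-methoxy-3-methyl-2-(3,4,5-trimethoxyphenyl)benzofuran-6-ol. A benzene ring (ring A, C3a to C7a) is fused to a furan ring (ring B, O1, C2, C3); a 3,4,5-trimethoxyphenyl ring (ring C) is attached to C2 by a single bond and a methyl group sits on C3. Ring A is substituted everywhere except C4: methoxy on C5, a free hydroxyl on C6 and an allyl group on C7, so three different substituents and the two fusion atoms stand in an unbroken row. The molecule has no stereocentre and no stereogenic double bond, so the problem is one of regiochemistry and chemoselectivity only. The fragile parts are the terminal allyl group (shift into conjugation under strong base or metal hydrides, attack by peracids, acid-promoted closure onto a neighbouring free phenol), the free C6 phenol on a very electron-rich ring (oxidation), and the electron-rich C2=C3 bond. The real difficulty is to annulate ring B onto the O1-C7a-C3a edge of ring A while the C7 allyl group is in place, and to tell the two ring-A oxygens (O1 and the C6 oxygen) apart. The key step uses the fact that C2, C3, the C3 methyl group and ring C together are the skeleton of an aryl ethyl ketone, while O1, C7a and C3a are the oxygen, ipso carbon and one ortho CH of a phenol. Tied through an N-O bond as an O-aryl ketoxime, the two halves can be joined at C3-C3a by a [3,3] shift and at O1-C2 by condensation, with the C7 allyl group blocking the second ortho carbon.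

## Logic of the disconnections

15 back to 14: the O-acyl bond on the C6 oxygen is cut, i.e. the phenol is carried as a pivalate. A free phenol ortho to the allyl group would be exposed to acid-induced ring closure and to oxidation during furan formation, and the two ring-A oxygens must be distinguishable earlier. The gain in simplicity is small but the protection is essential. The forward step must cleave a hindered aryl ester without moving the allyl double bond or oxidizing the phenoxide.

14 back to 10: C3-C3a and O1-C2 are cut together. This removes ring B and both of its new skeletal bonds in one operation and divides the molecule into a ring-A aryloxy unit and a ring-C propiophenone unit. The forward step needs a single direction of enamine formation, one free ortho carbon on the aryloxy ring, and an acid that spares the ester and the alkene in an anhydrous medium.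

10 back to 8 and 9: the C=N bond is cut. The route becomes convergent and 9 is a commercial ketone. The forward condensation must be fast and mildly acidic, because the aryloxyamine is a weak nucleophile and does not keep well.

8 back to 7: the N-O bond is cut, leading to a phenol and an electrophilic NH2 source. A phenol is far easier to reach here than an aryl halide or boronic acid. The forward step needs exactly one free phenolic oxygen and an ester bulky enough to resist acyl transfer to a phenoxide or to the aminooxy group.

7 back to 5 (through 6): the aryl C-O bond of the new phenol is traced to an aryl C-CHO bond. The formyl-bearing carbon of 1 sits para to the methoxy group, exactly where O1 is required, and that para donor makes the aryl group migrate in the peracid oxidation. The forward step must oxidize the aldehyde faster than the terminal alkene, and must remove the formate while leaving the pivalate.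

5 back to 4: the O-acyl bond is cut. Acylation comes before the oxidation, so the hydroxyl released by the Claisen step is capped while the future O1 is still a formyl group and the two phenols never coexist unprotected. An oxidation-first order would need a temporary silyl group on O1 and two more steps.

4 back to 3: the bond between the ring carbon (future C7) and the allyl CH2 is cut. An aromatic Claisen rearrangement installs it: of the two ortho carbons of the allyloxy group one bears the methoxy group, so the allyl group can only arrive between the oxygen and the formyl-bearing carbon. The forward step needs only heat.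

3 back to 1 and 2: the O-allyl bond is cut. Both fragments are bulk chemicals, and 1 already holds the methoxy group, the future C6 oxygen and the future O1 position in the correct 1,2,4 relationship. The forward step is a simple phenol alkylation.

## Other disconnections considered

Alternative 1: The cut is C2-C3 and O1-C2, leaving ring A with O1 and C3 as an o-quinone methide precursor, the sulfone A2, and C2 with ring C as the benzylic sulfonium salt A3. In the forward step Cs2CO3 would expel sulfinate from A2, the ylide from A3 would add to the exocyclic carbon, and the phenoxide would displace the sulfide to close the trans-dihydrobenzofuran A1.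
- In its favour: it is convergent, runs under mild base near room temperature, and involves no N-O bond or labile aryloxyamine; on mildness it is the better plan. It forms two ring-B bonds in one step, which equals the chosen plan, and its regiochemistry is equally secure because O1 and C3 are already on ring A.
- Against it: A1 is at the wrong oxidation level. Its two stereocentres serve no purpose and must be erased by dehydrogenation, and quinone-type oxidants would threaten the allyl CH2, which is both benzylic and allylic on an electron-rich ring. The MOM group must then be removed with acid next to the allyl group. A2 needs a ring-A phenol of the same complexity as 7 plus an ortho sulfonylethylation.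
- Comparison: structurally both plans join a ring-A phenol to a ring-C unit, but here C3 comes from ring A and not from the ketone. Mechanistically it is a polar base-mediated annulation against an acid-mediated pericyclic one. On step economy the chosen plan should be about two steps shorter and needs no redox correction.

Alternative 2: The cut is O1-C2 alone, made by ring contraction of the bromocoumarin A5. In the forward step hot aqueous NaOH would open the lactone and the phenoxide would displace the vinylic bromide by addition-elimination, giving the acid A4.
- In its favour: the chemistry is robust and scalable, the coumarin would come from a Pechmann condensation, and the C3 methyl group is placed without ambiguity. The carboxyl group is a handle for varying the 2-aryl group, so for analogue work it is the better plan. A late O-allylation and Claisen shift to C7 would reveal the C6 phenol without a final deprotection, also a point in its favour.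
- Against it: A4 carries neither ring C nor the allyl group. The C2-aryl bond must be made afterwards by decarboxylative cross-coupling with a trimethoxyphenyl halide (for example Pd(OAc)2 with Ag2CO3), followed by debenzylation, allylation and Claisen rearrangement. The key step therefore builds one skeletal bond against two, the sequence is linear, and CO2 and bromine are discarded.
- Comparison: the step count should be about equal (eight to nine). The chosen plan is better in convergence and in what the ring-forming step achieves; Alternative 2 is better in the stability of its intermediates.

Alternative 3: The cut is O1-C7a. In the forward step FeCl3 would oxidize the alpha-aryl ketone A7 so that the enol oxygen bonds to the ring carbon para to the methoxy group, giving A6. A Claisen rearrangement of A6 would then move the allyl group to C7 (C5 is blocked) and free the C6 phenol, which is the target itself.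
- In its favour: A7 should be available from ketone 9 in one palladium-catalysed alpha-arylation, so the target would be reached in about four steps without any protecting group. On step economy and protecting-group economy it is clearly the better plan. It equals the chosen plan in using 9 and in fixing the allyl position by a Claisen shift onto the only free ortho carbon.
- Against it: the ring closure is an oxidation with stoichiometric trivalent iron on a substrate with two very electron-rich arenes, where oxidative aryl-aryl coupling and chlorination can compete. The allyl aryl ether is sensitive to Lewis acids. A simple ketone without a second activating carbonyl enolizes reluctantly. The choice between the two ortho carbons rests on electronic preference and not on a blocking group.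
- Comparison: the chosen plan is redox-neutral and its site of ring closure is fixed by substitution, so it is the better plan in mechanistic security. It is the weaker plan in length.

Key step: step 7

Remark: oxime ether 10 is drawn as its (E) isomer; any (Z) isomer would be carried along, because acid equilibrates both through the protonated C=N bond before the rearrangement.

## Route

Step 1
Reactants: 1 isovanillin (3-hydroxy-4-methoxybenzaldehyde); 2 allyl bromide
Product: 3 3-(allyloxy)-4-methoxybenzaldehyde
Conditions: K2CO3, DMF, rt to 50 °C
Reagents that add atoms: none
Why: Williamson ether synthesis; the phenoxide is the only nucleophile formed by K2CO3 and attacks the allylic bromide by SN2, the aldehyde being inert.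

Step 2
Reactants: 3 3-(allyloxy)-4-methoxybenzaldehyde
Product: 4 2-allyl-3-hydroxy-4-methoxybenzaldehyde
Conditions: neat, N2, 190-200 °C
Reagents that add atoms: none
Why: Aromatic Claisen rearrangement; one ortho carbon of the allyloxy group bears the methoxy group, so the [3,3] shift and enolization should place the allyl group on the carbon between the oxygen and the formyl-bearing carbon, the future C7.

Step 3
Reactants: 4 2-allyl-3-hydroxy-4-methoxybenzaldehyde
Product: 5 2-allyl-3-formyl-6-methoxyphenyl pivalate
Conditions: PivCl, Et3N, DMAP (cat.), CH2Cl2, 0 °C to rt
Reagents that add atoms: pivaloyl chloride, CC(C)(C)C(=O)Cl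
Why: DMAP-catalysed O-acylation through the acylpyridinium ion copes with a phenol flanked by two ortho groups. The bulky ester is chosen because it should resist acid, phenoxides and amine nucleophiles in steps 4 to 7.

Step 4
Reactants: 5 2-allyl-3-formyl-6-methoxyphenyl pivalate
Product: 7 2-allyl-3-hydroxy-6-methoxyphenyl pivalate, via aryl formate 6 (not isolated)
Conditions: mCPBA (1.3 equiv), CH2Cl2, 0 °C to rt; aq. Na2S2O3/NaHCO3 wash; then Et3N (cat.), MeOH, 0 °C to rt
Reagents that add atoms: mCPBA, O=C(OO)c1cccc(Cl)c1
Why: Baeyer-Villiger (Dakin-type) oxidation; the para methoxy group makes the aryl group migrate in the Criegee intermediate, and the electron-rich aldehyde should react faster with the peracid than the monosubstituted alkene. The formate is far more labile than the hindered pivalate, so amine-catalysed methanolysis should free only the new phenol.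

Step 5
Reactants: 7 2-allyl-3-hydroxy-6-methoxyphenyl pivalate
Product: 8 2-allyl-3-(aminooxy)-6-methoxyphenyl pivalate
Conditions: KOt-Bu (1.0 equiv), DMF, 0 °C; then 2,4-(O2N)2C6H3ONH2 (1.1 equiv), 0 °C to rt; used at once
Reagents that add atoms: O-(2,4-dinitrophenyl)hydroxylamine, NOc1ccc(cc1[N+](=O)[O-])[N+](=O)[O-]
Why: Electrophilic amination of a phenoxide; the phenoxide oxygen attacks the nitrogen of the reagent and displaces the stabilized 2,4-dinitrophenoxide. Only one phenolic oxygen is free, and the pivalate is too hindered for acyl transfer.

Step 6
Reactants: 8 2-allyl-3-(aminooxy)-6-methoxyphenyl pivalate; 9 1-(3,4,5-trimethoxyphenyl)propan-1-one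
Product: 10 (E)-1-(3,4,5-trimethoxyphenyl)propan-1-one O-[2-allyl-4-methoxy-3-(pivaloyloxy)phenyl] oxime
Conditions: conc. HCl (cat.), EtOH, rt to 40 °C
Reagents that add atoms: none
Why: Acid-catalysed condensation of an O-substituted hydroxylamine with a ketone (oxime ether formation). The isomer with the aryloxy group anti to ring C should prevail, and the geometry is of no consequence for step 7.

Step 7
Reactants: 10 (E)-1-(3,4,5-trimethoxyphenyl)propan-1-one O-[2-allyl-4-methoxy-3-(pivaloyloxy)phenyl] oxime
Product: 14 7-allyl-5-methoxy-3-methyl-2-(3,4,5-trimethoxyphenyl)benzofuran-6-yl pivalate, via N-aryloxy enamine 11 (not isolated), via ortho-hydroxyaryl ketimine 12 (not isolated), via 2-aminodihydrobenzofuran 13 (not isolated)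
Conditions: HCl (4 M in 1,4-dioxane, 3 equiv), 65 °C
Reagents that add atoms: none
Why: Acid protonates the oxime nitrogen and tautomerizes the C=N bond towards the ethyl group, the only side with alpha hydrogens, to give the N-aryloxy enamine 11. Its weak N-O bond breaks in a concerted [3,3]-sigmatropic shift that joins the enamine beta carbon (future C3) to the unsubstituted ortho carbon of ring A (future C3a); enolization of the resulting cyclohexadienone restores the arene as the ketimine 12. The phenolic oxygen then adds to the protonated imine carbon in a 5-exo-trig closure that forms O1-C2 and ring B as the aminal 13, and loss of ammonia, trapped as NH4Cl, aromatizes the furan. The closest known reaction type is the acid-mediated rearrangement and cyclization of O-aryl ketoxime ethers to benzofurans, the oxygen counterpart of the Fischer indole synthesis. No stereocentre remains, the transient ones in 12 and 13 being erased on aromatization. The step needs regioselectivity between the two ortho carbons and a single direction of enamine formation: the allyl group occupies one ortho carbon, where a shift would give a crowded dienone that cannot enolize, and the aryl side of the ketone has no alpha hydrogen, so C3 must carry the methyl group. The pivalate keeps the C6 oxygen from closing onto the allyl group under acid, and the anhydrous medium avoids hydrolysis of the C=N bond.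

Step 8
Reactants: 14 7-allyl-5-methoxy-3-methyl-2-(3,4,5-trimethoxyphenyl)benzofuran-6-yl pivalate
Product: 15 7-allyl-5-methoxy-3-methyl-2-(3,4,5-trimethoxyphenyl)benzofuran-6-ol
Conditions: K2CO3, MeOH/THF, 40 °C, Ar; then aq. NH4Cl
Reagents that add atoms: none
Why: Base-mediated transesterification (methanolysis) of an aryl ester, helped by the good phenoxide leaving group. K2CO3 in methanol is too mild to move the allyl double bond into conjugation, and argon protects the electron-rich phenoxide from oxidation.

## Compound list

1 | isovanillin (3-hydroxy-4-methoxybenzaldehyde) | COc1ccc(C=O)cc1O | starting material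
2 | allyl bromide (3-bromoprop-1-ene) | C=CCBr | starting material
3 | 3-(allyloxy)-4-methoxybenzaldehyde | C=CCOc1cc(C=O)ccc1OC | intermediate
4 | 2-allyl-3-hydroxy-4-methoxybenzaldehyde | C=CCc1c(C=O)ccc(OC)c1O | intermediate
5 | 2-allyl-3-formyl-6-methoxyphenyl pivalate | C=CCc1c(C=O)ccc(OC)c1OC(=O)C(C)(C)C | intermediate
6 | 2-allyl-3-(formyloxy)-6-methoxyphenyl pivalate | C=CCc1c(OC=O)ccc(OC)c1OC(=O)C(C)(C)C | intermediate (not isolated)
7 | 2-allyl-3-hydroxy-6-methoxyphenyl pivalate | C=CCc1c(O)ccc(OC)c1OC(=O)C(C)(C)C | intermediate
8 | 2-allyl-3-(aminooxy)-6-methoxyphenyl pivalate | C=CCc1c(ON)ccc(OC)c1OC(=O)C(C)(C)C | intermediate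
9 | 1-(3,4,5-trimethoxyphenyl)propan-1-one | CCC(=O)c1cc(OC)c(OC)c(OC)c1 | starting material
10 | (E)-1-(3,4,5-trimethoxyphenyl)propan-1-one O-[2-allyl-4-methoxy-3-(pivaloyloxy)phenyl] oxime | C=CCc1c(O/N=C(\CC)c2cc(OC)c(OC)c(OC)c2)ccc(OC)c1OC(=O)C(C)(C)C | intermediate
11 | 2-allyl-6-methoxy-3-({[1-(3,4,5-trimethoxyphenyl)prop-1-en-1-yl]amino}oxy)phenyl pivalate (alkene geometry not defined) | C=CCc1c(ONC(=CC)c2cc(OC)c(OC)c(OC)c2)ccc(OC)c1OC(=O)C(C)(C)C | intermediate (not isolated)
12 | 2-allyl-3-hydroxy-4-[1-imino-1-(3,4,5-trimethoxyphenyl)propan-2-yl]-6-methoxyphenyl pivalate (racemic) | C=CCc1c(O)c(C(C)C(=N)c2cc(OC)c(OC)c(OC)c2)cc(OC)c1OC(=O)C(C)(C)C | intermediate (not isolated)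
13 | 7-allyl-2-amino-5-methoxy-3-methyl-2-(3,4,5-trimethoxyphenyl)-2,3-dihydrobenzofuran-6-yl pivalate (mixture of diastereomers) | C=CCc1c(OC(=O)C(C)(C)C)c(OC)cc2c1OC(N)(c1cc(OC)c(OC)c(OC)c1)C2C | intermediate (not isolated)
14 | 7-allyl-5-methoxy-3-methyl-2-(3,4,5-trimethoxyphenyl)benzofuran-6-yl pivalate | C=CCc1c(OC(=O)C(C)(C)C)c(OC)cc2c(C)c(-c3cc(OC)c(OC)c(OC)c3)oc12 | intermediate
15 | 7-allyl-5-methoxy-3-methyl-2-(3,4,5-trimethoxyphenyl)benzofuran-6-ol | C=CCc1c(O)c(OC)cc2c(C)c(-c3cc(OC)c(OC)c(OC)c3)oc12 | target

## Step count and least certain steps

Total step count: 8. Longest linear sequence: 8 steps (1 to 15); ketone 9 enters at step 6.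

Step 7 (key step). The most likely failure is cleavage of the N-O bond without C-C bond formation (acid-induced solvolysis back towards phenol and ketone), because the para-alkoxy aryloxy group favours heterolysis and the hindered, electron-rich aryl ketone forms its enamine slowly. Some loss of the pivalate on long heating is a second risk. Fallback, from 10 and back at 14: trigger the shift by N-acylation and not by protonation. (CF3CO)2O in CH2Cl2 at 0 °C should convert 10 into the N-trifluoroacetyl ene-hydroxylamine F1, which should rearrange below room temperature and close to the 2-(trifluoroacetamido)-2,3-dihydrobenzofuran F2, a neutral and isolable compound. Separate treatment of F2 with CF3CO2H at 40 °C would eliminate trifluoroacetamide and give 14. Ring construction and aromatization become two distinct operations, and no hot mineral acid meets the N-O bond.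

Step 5. The most likely failures are amination at carbon or oxidative breakdown of the electron-rich phenoxide, attack of the phenoxide on the dinitroarene ring of the reagent, and decay of the free aryloxyamine during handling. Fallback, from 7 and back at 10 (bypassing 8): make the aryl-O bond by copper-mediated oxidative coupling. Phenol 7 with Tf2O and pyridine in CH2Cl2 at 0 °C would give the aryl triflate F3. Miyaura-type borylation (Pd(OAc)2, XPhos, B2(OH)4, KOAc, EtOH, 80 °C) would give the arylboronic acid F4. Ketone 9 with NH2OH·HCl and NaOAc in EtOH would give the ketoxime F5. Chan-Lam coupling of F4 with F5 (Cu(OAc)2, pyridine, 4 Å MS, 1,2-dichloroethane, air, rt) would form 10 directly.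

Step 4. The most likely failure is epoxidation of the terminal alkene in competition with the Baeyer-Villiger oxidation. Migration of hydride instead of aryl is a second risk, because the meta acyloxy group lowers the migratory aptitude of the ring. Fallback, from 3 and back at 7: oxidize before the Claisen rearrangement, while the alkene is still a less nucleophilic allyl ether. mCPBA in CH2Cl2 would convert 3 into the aryl formate F6, and Et3N in MeOH would give the phenol F7. TBSCl and imidazole in DMF would give the silyl ether F8. Heating at 200 °C (Claisen rearrangement) would give the 2-allylphenol F9. PivCl, Et3N and DMAP would give the silyl-protected pivalate F10, and TBAF with AcOH in THF at 0 °C would release 7. This costs two more steps.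

Step 6. The most likely failure is slow condensation between the weakly nucleophilic aryloxyamine and the hindered, electron-rich ketone, which would leave 8 time to decompose. Fallback, from 9 and back at 10: replace the ketone by a more electrophilic ketal. HC(OMe)3 and p-TsOH (cat.) in MeOH would convert 9 into the dimethyl ketal F11, which ionizes readily to an oxocarbenium ion. Compound 8 and F11 with PPTS in CH2Cl2 at rt should give 10 with loss of methanol and without water being formed.

Step 8. The most likely failure is incomplete cleavage of the pivalate, which lies between two ortho substituents, or oxidation of the phenoxide if air enters during prolonged warming. Fallback, from 14 and back at 15: reductive cleavage in place of solvolysis, with i-Bu2AlH (2.2 equiv) in CH2Cl2 at -78 °C, which removes the acyl group as its alcohol under non-basic conditions. No new compound arises (entry F0).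

## Further compounds

F1 | step 7 | N-[2-allyl-4-methoxy-3-(pivaloyloxy)phenoxy]-2,2,2-trifluoro-N-[1-(3,4,5-trimethoxyphenyl)prop-1-en-1-yl]acetamide | C=CCc1c(ON(C(=O)C(F)(F)F)C(=CC)c2cc(OC)c(OC)c(OC)c2)ccc(OC)c1OC(=O)C(C)(C)C
F2 | step 7 | 7-allyl-5-methoxy-3-methyl-2-(2,2,2-trifluoroacetamido)-2-(3,4,5-trimethoxyphenyl)-2,3-dihydrobenzofuran-6-yl pivalate (mixture of diastereomers) | C=CCc1c(OC(=O)C(C)(C)C)c(OC)cc2c1OC(NC(=O)C(F)(F)F)(c1cc(OC)c(OC)c(OC)c1)C2C
F3 | step 5 | 2-allyl-6-methoxy-3-{[(trifluoromethyl)sulfonyl]oxy}phenyl pivalate | C=CCc1c(OS(=O)(=O)C(F)(F)F)ccc(OC)c1OC(=O)C(C)(C)C
F4 | step 5 | [2-allyl-4-methoxy-3-(pivaloyloxy)phenyl]boronic acid | C=CCc1c(B(O)O)ccc(OC)c1OC(=O)C(C)(C)C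
F5 | step 5 | (E)-1-(3,4,5-trimethoxyphenyl)propan-1-one oxime | CC/C(=N\O)c1cc(OC)c(OC)c(OC)c1
F6 | step 4 | 3-(allyloxy)-4-methoxyphenyl formate | C=CCOc1cc(OC=O)ccc1OC
F7 | step 4 | 3-(allyloxy)-4-methoxyphenol | C=CCOc1cc(O)ccc1OC
F8 | step 4 | [3-(allyloxy)-4-methoxyphenoxy](tert-butyl)dimethylsilane | C=CCOc1cc(O[Si](C)(C)C(C)(C)C)ccc1OC
F9 | step 4 | 2-allyl-3-[(tert-butyldimethylsilyl)oxy]-6-methoxyphenol | C=CCc1c(O[Si](C)(C)C(C)(C)C)ccc(OC)c1O
F10 | step 4 | 2-allyl-3-[(tert-butyldimethylsilyl)oxy]-6-methoxyphenyl pivalate | C=CCc1c(O[Si](C)(C)C(C)(C)C)ccc(OC)c1OC(=O)C(C)(C)C
F11 | step 6 | 5-(1,1-dimethoxypropyl)-1,2,3-trimethoxybenzene | CCC(OC)(OC)c1cc(OC)c(OC)c(OC)c1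
F0 | step 8 | none | none
A1 | alternative 1 | rac-trans-7-allyl-5-methoxy-6-(methoxymethoxy)-3-methyl-2-(3,4,5-trimethoxyphenyl)-2,3-dihydrobenzofuran | C=CCc1c(OCOC)c(OC)cc2c1O[C@@H](c1cc(OC)c(OC)c(OC)c1)[C@@H]2C
A2 | alternative 1 | rac-2-allyl-4-methoxy-3-(methoxymethoxy)-6-(1-tosylethyl)phenol | C=CCc1c(O)c(C(C)S(=O)(=O)c2ccc(C)cc2)cc(OC)c1OCOC
A3 | alternative 1 | dimethyl(3,4,5-trimethoxybenzyl)sulfonium bromide | C[S+](C)Cc1cc(OC)c(OC)c(OC)c1.[Br-]
A4 | alternative 2 | 6-(benzyloxy)-5-methoxy-3-methylbenzofuran-2-carboxylic acid | Cc1c(C(=O)O)oc2cc(OCc3ccccc3)c(OC)cc12
A5 | alternative 2 | 7-(benzyloxy)-3-bromo-6-methoxy-4-methyl-2H-chromen-2-one | Cc1c(Br)c(=O)oc2cc(OCc3ccccc3)c(OC)cc12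
A6 | alternative 3 | 6-(allyloxy)-5-methoxy-3-methyl-2-(3,4,5-trimethoxyphenyl)benzofuran | C=CCOc1cc2oc(-c3cc(OC)c(OC)c(OC)c3)c(C)c2cc1OC
A7 | alternative 3 | rac-2-[4-(allyloxy)-3-methoxyphenyl]-1-(3,4,5-trimethoxyphenyl)propan-1-one | C=CCOc1ccc(C(C)C(=O)c2cc(OC)c(OC)c(OC)c2)cc1OC
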